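## Structural features

The target is a (2S)-flavanone. Aromatic ring A (C4a, C5, C6, C7, C8, C8a) is fused through C4a and C8a to the dihydropyranone ring C (O1, C2, C3, C4=O), and C2 carries the resorcinol-type ring B. C2 is the only stereocentre and has no stereogenic neighbour, so its configuration must be set absolutely. Ring A is a phloroglucinol with oxygens on C5, C7 and C8a (the last being O1 of ring C) and a (2E,6E)-farnesyl chain on C6, between the two free hydroxyls. The fragile parts are the three trisubstituted chain alkenes (proton- or halonium-induced cyclization, also onto an ortho phenol) and the O1–C2 bond β to the ketone, which opens under base by retro-oxa-Michael reaction and racemizes C2. The meta oxygens of ring B do not stabilize a cation at C2, so mild acid is less dangerous to the stereocentre than base. The real difficulty is regiochemical: the chain must sit on C6 and not on C8 of a nearly symmetrical trioxygenated ring, one oxygen (on C8a) must be told apart from the other two, and C2 must be created without touching the chain. The key step uses the fact that C6 lies para to C8a: before ring C exists, ring A has a mirror plane through C6 and C8a, and a benzannulation can deliver it with the C8a hydroxyl free, the C5 and C7 oxygens silylated and the chain on C6.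

## Logic of the disconnections

**24 to 23.** The four aryl O–Si bonds are cut last. One kind of protecting group on all phenols allows a single buffered fluoride step. The forward step must stay near neutral so that ring C does not open.

**23 to 21.** The C4–C4a bond is cut, opening ring C to an aryl ether acid. The two ring carbons ortho to the ether oxygen in 21 are equivalent, so closure can only place the chain on C6. The forward acylation must be mild enough to spare the alkenes and silyl ethers; it passes through 22.

**21 to 20.** The acid is traced to its methyl ester. The forward cleavage must avoid alkali, which would expel the aryloxide by β-elimination and attack the aryl silyl ethers.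

**20 to 15 and 19.** The O1–C2 bond is cut, separating ring A from the ring B three-carbon unit. This is the convergent point and it carries the stereocentre: displacement at the carbinol carbon of 19 with inversion gives the S ether. The forward step needs substitution to outrun β-elimination.

**15 to 6 and 10.** The key cut removes C8–C8a, C6–C7 and C4a–C8a and dissolves ring A into a four-membered ring and a two-carbon alkyne. All regiochemistry of ring A is transferred to the polarity of a ketene and an ynol ether. The forward step needs matched polarity and an alkyne that reacts before the chain alkenes.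

**6 to 5.** Two ring bonds of the cyclobutenone are cut, leaving an ynol silyl ether and a two-carbon ketene unit. This makes 6 in one step with the silyl group already on oxygen, with no hydrolysis and re-silylation of a vinylogous ester. The forward cycloaddition must be regioselective.

**5 to 2.** The alkyne C–O bond and the O–Si bond are cut, leading to a terminal alkyne. The forward step needs oxygen transfer to an acetylide and silylation on oxygen, not carbon.

**2 to 1.** The allyl–alkynyl C–C bond is cut, giving a commercial allylic bromide and an ethynyl metal reagent. The forward step must couple at the primary carbon without allylic transposition.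

**10 to 7.** The same C–O and O–Si cuts lead to acetylene. The forward step must cope with an unstable monometallated acetylene.

**19 to 18.** The C–H bond at the carbinol carbon is cut. An aryl ketone next to an ester is a reliable substrate for catalytic enantioselective reduction; the forward step needs high facial selectivity.

**18 to 17.** The bond between the ketone carbon and the methylene is cut, giving an aryl ester and an acetate enolate. The forward step is a crossed condensation that must not scramble esters or strip silyl ethers.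

**17 to 16.** The two aryl O–Si bonds are cut, leading to a commercial dihydroxy ester.

## Other disconnections considered

**Alternative 1:** The cut is made at C8a–O1 and C4a–C4 together. Ring A arrives as 4-farnesyl-3,5-bis(methoxymethoxy)benzyne A2, and the three-carbon bridge with ring B as (3R)-3-[3,5-bis(methoxymethoxy)phenyl]-3-(triisopropylsilyloxy)propanoic acid A3. In the forward step fluoride would release A2. The carboxylate oxygen would add to the aryne carbon remote from the flanking acetal (the future C8a). The aryl anion next to that acetal (C4a) would then take the acyl group, giving the ortho-hydroxyaryl ketone A1 without closing a ring. Ring C would follow by freeing the secondary alcohol and displacing it with the phenol with inversion.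

- In its favour: two bonds to ring A form in one operation, with regiochemistry set by the polarization of the oxygenated aryne. No electrophilic acylation is run near the chain, which is better than step 11 of the chosen plan. The stereocentre passes through the coupling as a silyl ether, so no elimination-prone intermolecular etherification is needed, which is better than step 9.
- Against it: A2 needs a pentasubstituted ortho-silyl aryl sulfonate precursor, so the C6/C8 problem is only moved into a longer classical ring A synthesis. The acyl shift must compete with simple protonation of a hindered aryl anion. Fluoride may attack the secondary silyl ether, and a β-oxygenated ketone eliminates easily. The last step must remove four acetals with acid while two free phenols flank the chain, which invites chroman formation; the fluoride end game of the chosen plan is safer.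
- Comparison: convergence is equal. Ring A regiocontrol is better in the chosen plan. The operations after fragment union are fewer here (about three against four), which is a point for A1, but the total count is expected to be higher.

**Alternative 2:** The cut is at C4a–C5, so ring A is the last ring formed. The precursor is methyl 2-farnesyl-4-[(2S)-2-[3,5-bis(methoxymethoxy)phenyl]-4-oxo-3,4-dihydro-2H-pyran-6-yl]-3-oxobutanoate A5, in which the chain already sits on the future C6. A magnesium alkoxide would enolize the side chain. The vinylogous enolate carbon C4a would attack the ester carbon C5, and loss of methanol with tautomerization would give (2S)-6-farnesyl-5,7-dihydroxy-3',5'-bis(methoxymethoxy)flavanone A4.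

- In its favour: the route is biomimetic and the chain position is fixed in the open chain, so regiochemistry is as unambiguous as in the chosen plan (equal). Ring A appears with both hydroxyls free, so it needs no protecting groups (better). The stereocentre could come from a catalytic enantioselective hetero-Diels–Alder reaction of the ring B aldehyde, which is equal to or better than reduction plus inversion.
- Against it: A5 has a doubly activated methine, and its assembly and selective C-farnesylation are not trivial. Under the basic conditions, deprotonation at C3 can open ring C at O1–C2. The product A4 is itself a 5,7-dihydroxyflavanone that opens in alkoxide, so C2 is exposed to racemization twice. A competing condensation of C8 onto C4 is possible. The acid needed to remove the acetals meets a chain flanked by free phenols.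
- Comparison: the step count is probably similar. Stereochemical integrity is weaker than in the chosen plan, which exposes C2 only to near-neutral or cold, mildly acidic media.

**Alternative 3:** The cut is at C2–C3. Ring A is complete and carries a diazomethyl ketone on C4a and the ring B benzyl group on the C8a oxygen: 2-diazo-1-[2-{[3,5-bis(tert-butyldimethylsilyloxy)phenyl]methoxy}-5-farnesyl-4,6-bis(tert-butyldimethylsilyloxy)phenyl]ethan-1-one A7. A chiral dirhodium carboxylate (divalent rhodium) would generate a carbenoid at C3. Insertion into the benzylic C–H bond of the ether would form C2–C3, ring C and the stereocentre in (2S)-6-farnesyl-5,7,3',5'-tetrakis(tert-butyldimethylsilyloxy)flavanone A6.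

- In its favour: ring and stereocentre come from an achiral precursor in one catalytic step, which is better in step economy than the two-step reduction and inversion of the chosen plan. Protection is all silyl and the end game is the same fluoride step (equal).
- Against it: the insertion must form a six-membered ring. Attack of the ether oxygen on the carbenoid gives a five-membered oxonium ylide, and a benzyl shift from it would lead to a benzofuranone. An acceptor-only carbenoid is unselective, and the three trisubstituted alkenes are good cyclopropanation partners. Enantiocontrol with terminal diazoketones is uncertain. A7 requires acylation of diazomethane by a hindered 2,6-dioxygenated benzoyl chloride. Ring A regiochemistry still has to be solved classically.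
- Comparison: the alternative is shorter on paper after ring A, but its mechanism has more unproductive channels. The chosen plan is longer at the end and relies on better understood bond formations.

Key step: step 5

Assumption: the (R,R)-configured ruthenium catalyst of step 8 is taken to give the (R)-carbinol, as it does for aryl ketones in which the aryl group outranks the second carbon substituent; ketene is taken as a gas stream from a ketene generator.

## Route

Step 1
Reactants: 1 (2E,6E)-farnesyl bromide
Product: 2 (4E,8E)-5,9,13-trimethyltetradeca-4,8,12-trien-1-yne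
Conditions: HC≡CMgBr (1.5 equiv), CuCl (5 mol%), THF, 0 °C → rt
Reagents that add atoms: ethynylmagnesium bromide, C#C[Mg]Br
Why: Copper-catalysed allyl–alkynyl cross-coupling of a Grignard reagent with a primary allylic bromide; attack at the unhindered CH2 terminus (the other allylic terminus is fully substituted) leaves the 2E alkene in place. The excess of the ethynyl reagent holds back a second alkylation at the new terminal alkyne.

Step 2
Reactants: 2 (4E,8E)-5,9,13-trimethyltetradeca-4,8,12-trien-1-yne
Product: 5 triisopropyl{[(4E,8E)-5,9,13-trimethyltetradeca-4,8,12-trien-1-yn-1-yl]oxy}silane, via lithium acetylide 3 (not isolated), via lithium ynolate 4 (not isolated)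
Conditions: n-BuLi, THF, −78 °C; t-BuOOLi (from t-BuOOH and LiN(SiMe3)2), −78 → 0 °C; TIPSOTf, −78 → 0 °C
Reagents that add atoms: tert-butyl hydroperoxide (used as its lithium salt), CC(C)(C)OO; triisopropylsilyl trifluoromethanesulfonate, CC(C)[Si](OS(=O)(=O)C(F)(F)F)(C(C)C)C(C)C
Why: Electrophilic oxygen transfer from the lithium peroxide to the lithium acetylide gives the ynolate (acetylide oxidation), and the bulky silyl triflate captures it on oxygen (O-silylation of an ynolate to a siloxyalkyne). At −78 °C the base removes only the acetylenic proton, and the peroxide anion does not epoxidize isolated alkenes.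

Step 3
Reactants: 5 triisopropyl{[(4E,8E)-5,9,13-trimethyltetradeca-4,8,12-trien-1-yn-1-yl]oxy}silane
Product: 6 2-[(2E,6E)-farnesyl]-3-(triisopropylsilyloxy)cyclobut-2-en-1-one
Conditions: CH2=C=O (gas stream, excess), CH2Cl2, 0 °C → rt
Reagents that add atoms: ketene, C=C=O
Why: Thermal [2+2] cycloaddition of ketene with an electron-rich siloxyalkyne, a known entry to 3-siloxycyclobutenones; the ketene carbonyl carbon bonds to the nucleophilic alkyne carbon that bears the chain, which puts the chain on C2 and the silyloxy group on C3. The isolated chain alkenes are far poorer ketenophiles than the ynol ether.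

Step 4
Reactants: 7 acetylene
Product: 10 (triisopropylsilyloxy)acetylene, via lithium acetylide 8 (not isolated), via lithium ethynolate 9 (not isolated)
Conditions: n-BuLi, THF, −78 °C (7 in excess); t-BuOOLi (from t-BuOOH and LiN(SiMe3)2), −78 → −30 °C; TIPSOTf, −78 → 0 °C; distillation
Reagents that add atoms: tert-butyl hydroperoxide (used as its lithium salt), CC(C)(C)OO; triisopropylsilyl trifluoromethanesulfonate, CC(C)[Si](OS(=O)(=O)C(F)(F)F)(C(C)C)C(C)C
Why: The same acetylide oxidation and ynolate O-silylation as in step 2, applied to monolithium acetylide. Low temperature and an excess of acetylene guard against disproportionation to Li2C2, and the bulk of the silyl group steers silylation to oxygen.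

Step 5
Reactants: 6 2-[(2E,6E)-farnesyl]-3-(triisopropylsilyloxy)cyclobut-2-en-1-one; 10 (triisopropylsilyloxy)acetylene
Product: 15 4-[(2E,6E)-farnesyl]-3,5-bis(triisopropylsilyloxy)phenol, via vinylketene 11 (not isolated), via 4-vinylcyclobutenone 12 (not isolated), via dienylketene 13 (not isolated), via cyclohexadienone 14 (not isolated)
Conditions: 10 (2 equiv), toluene, 80 → 110 °C, argon, sealed vessel
Reagents that add atoms: none
Why: Danheiser benzannulation: heat opens 6 by four-electron conrotatory cleavage of its C1–C4 bond to vinylketene 11. The electrophilic ketene carbon of 11 bonds to the unsubstituted, nucleophilic carbon of 10 and the ketene α-carbon to the oxygen-bearing carbon in a regiospecific [2+2] cycloaddition (C8–C8a and C6–C7), giving 4-vinylcyclobutenone 12. A second four-electron opening gives dienylketene 13, whose six-electron disrotatory electrocyclization forms C4a–C8a and closes ring A as cyclohexadienone 14, which enolizes to 15. The closest known reaction type is the thermal annulation of cyclobutenones with siloxyalkynes to resorcinol monosilyl ethers; a 3-siloxycyclobutenone only adds a second silyloxy group to the same pattern. No stereocentre is created, because the quaternary carbon of 12 is transient and becomes planar on aromatization. The regiochemistry needed (free hydroxyl from the ketene carbonyl on C8a, para to the chain, both silyloxy groups meta to it) follows from matched polarity, the ynol ether being nucleophilic at its β-carbon and the ketene electrophilic at its carbonyl carbon. The chemoselectivity needed (alkyne before alkenes) rests on the high ketenophilicity of 10 and on the one-carbon link to the nearest chain alkene, which is too short for an intramolecular ketene–alkene cycloaddition. An excess of 10 keeps 15 from capturing 11 as an aryl ester, and the bulky silyl groups resist the 1,3-shift of silicon from oxygen to carbon at this temperature.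

Step 6
Reactants: 16 methyl 3,5-dihydroxybenzoate
Product: 17 methyl 3,5-bis(triisopropylsilyloxy)benzoate
Conditions: TIPSCl (2.4 equiv), imidazole, DMF, rt
Reagents that add atoms: triisopropylsilyl chloride, CC(C)[Si](Cl)(C(C)C)C(C)C
Why: Standard silylation of both phenols with a silyl chloride and imidazole; the methyl ester is untouched.

Step 7
Reactants: 17 methyl 3,5-bis(triisopropylsilyloxy)benzoate
Product: 18 methyl 3-[3,5-bis(triisopropylsilyloxy)phenyl]-3-oxopropanoate
Conditions: CH3CO2CH3, LiN(SiMe3)2 (3 equiv), THF, −78 → −20 °C; aq. NH4Cl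
Reagents that add atoms: methyl acetate, COC(C)=O
Why: Crossed Claisen condensation: the lithium enolate of methyl acetate acylates the non-enolizable aryl ester, and deprotonation of the β-keto ester by the excess base drives the equilibrium. Matching the acetate to the methyl ester avoids ester scrambling, and the low temperature protects the aryl silyl ethers from methoxide.

Step 8
Reactants: 18 methyl 3-[3,5-bis(triisopropylsilyloxy)phenyl]-3-oxopropanoate
Product: 19 methyl (3R)-3-[3,5-bis(triisopropylsilyloxy)phenyl]-3-hydroxypropanoate
Conditions: RuCl[(R,R)-TsDPEN](p-cymene) (1 mol%), HCO2H–Et3N (5:2), 30 °C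
Reagents that add atoms: none
Why: Noyori asymmetric transfer hydrogenation of an aryl ketone; the (R,R)-diamine complex delivers hydride and proton through a six-membered transition state in which the ligand NH and the η6-arene fix the aryl group, giving the (R)-carbinol. The ester and the aryl silyl ethers are inert to the formate system.

Step 9
Reactants: 15 4-[(2E,6E)-farnesyl]-3,5-bis(triisopropylsilyloxy)phenol; 19 methyl (3R)-3-[3,5-bis(triisopropylsilyloxy)phenyl]-3-hydroxypropanoate
Product: 20 methyl (3S)-3-[3,5-bis(triisopropylsilyloxy)phenyl]-3-{4-[(2E,6E)-farnesyl]-3,5-bis(triisopropylsilyloxy)phenoxy}propanoate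
Conditions: PPh3, DIAD, toluene, 0 °C → rt
Reagents that add atoms: none
Why: Mitsunobu etherification: the phenol (pKa near 10) displaces the oxyphosphonium group in an SN2 step with inversion, turning the (R)-alcohol into the (S)-ether that becomes C2. The meta-silyloxy groups of ring B do not stabilize a benzylic cation, so an ionization path that would erode the configuration is not favoured. Low temperature and a non-polar solvent hold back β-elimination to the cinnamate.

Step 10
Reactants: 20 methyl (3S)-3-[3,5-bis(triisopropylsilyloxy)phenyl]-3-{4-[(2E,6E)-farnesyl]-3,5-bis(triisopropylsilyloxy)phenoxy}propanoate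
Product: 21 (3S)-3-[3,5-bis(triisopropylsilyloxy)phenyl]-3-{4-[(2E,6E)-farnesyl]-3,5-bis(triisopropylsilyloxy)phenoxy}propanoic acid
Conditions: Me3SnOH, ClCH2CH2Cl, 70 °C; cold dilute aq. HCl
Reagents that add atoms: trimethyltin hydroxide, C[Sn](C)(C)O
Why: Methyl ester cleavage by hydroxide transfer from tin under nearly neutral conditions. Alkaline hydrolysis would risk β-elimination of the aryloxide and loss of aryl silyl ethers; this reagent should cause neither.

Step 11
Reactants: 21 (3S)-3-[3,5-bis(triisopropylsilyloxy)phenyl]-3-{4-[(2E,6E)-farnesyl]-3,5-bis(triisopropylsilyloxy)phenoxy}propanoic acid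
Product: 23 (2S)-6-[(2E,6E)-farnesyl]-5,7,3',5'-tetrakis(triisopropylsilyloxy)flavanone, via mixed trifluoroacetic anhydride 22 (not isolated)
Conditions: (CF3CO)2O (1.2 equiv), CH2Cl2, −20 → 0 °C; aq. NaHCO3
Reagents that add atoms: none
Why: Intramolecular Friedel–Crafts acylation through the mixed anhydride 22: the alkanoyl end is transferred to the ring carbon ortho to the ether oxygen, which three oxygen substituents activate, and ring C closes as a six-membered aryl ketone. The two ortho carbons are equivalent by symmetry, so only the isomer with the chain on C6 can form. C2 is not involved, and the cold, dilute acid that is released should spare the chain alkenes and the silyl ethers.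

Step 12
Reactants: 23 (2S)-6-[(2E,6E)-farnesyl]-5,7,3',5'-tetrakis(triisopropylsilyloxy)flavanone
Product: 24 (2S)-6-[(2E,6E)-farnesyl]-5,7,3',5'-tetrahydroxyflavanone (target, CNP0186816.1)
Conditions: Bu4NF–AcOH (1:1, 6 equiv), THF, 0 °C → rt
Reagents that add atoms: none
Why: Fluoride cleavage of four aryl silyl ethers. Acetic acid buffers the phenoxides so that the flavanone does not open by retro-oxa-Michael reaction and C2 keeps its configuration.

## Compound list

1 | (2E,6E)-farnesyl bromide | CC(C)=CCC/C(C)=C/CC/C(C)=C/CBr | starting material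
2 | (4E,8E)-5,9,13-trimethyltetradeca-4,8,12-trien-1-yne | CC(C)=CCC/C(C)=C/CC/C(C)=C/CC#C | intermediate
3 | lithium acetylide of 2 | CC(C)=CCC/C(C)=C/CC/C(C)=C/CC#C[Li] | intermediate
4 | lithium (4E,8E)-5,9,13-trimethyltetradeca-4,8,12-trien-1-yn-1-olate | CC(C)=CCC/C(C)=C/CC/C(C)=C/CC#C[O-].[Li+] | intermediate
5 | triisopropyl{[(4E,8E)-5,9,13-trimethyltetradeca-4,8,12-trien-1-yn-1-yl]oxy}silane | CC(C)=CCC/C(C)=C/CC/C(C)=C/CC#CO[Si](C(C)C)(C(C)C)C(C)C | intermediate
6 | 2-[(2E,6E)-farnesyl]-3-(triisopropylsilyloxy)cyclobut-2-en-1-one | CC(C)=CCC/C(C)=C/CC/C(C)=C/CC1=C(O[Si](C(C)C)(C(C)C)C(C)C)CC1=O | intermediate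
7 | acetylene | C#C | starting material
8 | lithium acetylide (HC≡CLi) | [Li]C#C | intermediate
9 | lithium ethynolate (HC≡COLi) | C#C[O-].[Li+] | intermediate
10 | (triisopropylsilyloxy)acetylene | C#CO[Si](C(C)C)(C(C)C)C(C)C | intermediate
11 | 2-[(2E,6E)-farnesyl]-3-(triisopropylsilyloxy)buta-1,3-dien-1-one | CC(C)=CCC/C(C)=C/CC/C(C)=C/CC(=C=O)C(=C)O[Si](C(C)C)(C(C)C)C(C)C | intermediate
12 | 4-[(2E,6E)-farnesyl]-3-(triisopropylsilyloxy)-4-[1-(triisopropylsilyloxy)vinyl]cyclobut-2-en-1-one (racemic, transient) | CC(C)=CCC/C(C)=C/CC/C(C)=C/CC1(C(=C)O[Si](C(C)C)(C(C)C)C(C)C)C(O[Si](C(C)C)(C(C)C)C(C)C)=CC1=O | intermediate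
13 | (3E)-4-[(2E,6E)-farnesyl]-3,5-bis(triisopropylsilyloxy)hexa-1,3,5-trien-1-one | O=C=C/C(O[Si](C(C)C)(C(C)C)C(C)C)=C(\C(=C)O[Si](C(C)C)(C(C)C)C(C)C)C/C=C(\C)CC/C=C(\C)CCC=C(C)C | intermediate
14 | 4-[(2E,6E)-farnesyl]-3,5-bis(triisopropylsilyloxy)cyclohexa-2,4-dien-1-one | CC(C)=CCC/C(C)=C/CC/C(C)=C/CC1=C(O[Si](C(C)C)(C(C)C)C(C)C)CC(=O)C=C1O[Si](C(C)C)(C(C)C)C(C)C | intermediate
15 | 4-[(2E,6E)-farnesyl]-3,5-bis(triisopropylsilyloxy)phenol | CC(C)=CCC/C(C)=C/CC/C(C)=C/Cc1c(O[Si](C(C)C)(C(C)C)C(C)C)cc(O)cc1O[Si](C(C)C)(C(C)C)C(C)C | intermediate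
16 | methyl 3,5-dihydroxybenzoate | COC(=O)c1cc(O)cc(O)c1 | starting material
17 | methyl 3,5-bis(triisopropylsilyloxy)benzoate | COC(=O)c1cc(O[Si](C(C)C)(C(C)C)C(C)C)cc(O[Si](C(C)C)(C(C)C)C(C)C)c1 | intermediate
18 | methyl 3-[3,5-bis(triisopropylsilyloxy)phenyl]-3-oxopropanoate | COC(=O)CC(=O)c1cc(O[Si](C(C)C)(C(C)C)C(C)C)cc(O[Si](C(C)C)(C(C)C)C(C)C)c1 | intermediate
19 | methyl (3R)-3-[3,5-bis(triisopropylsilyloxy)phenyl]-3-hydroxypropanoate | COC(=O)C[C@@H](O)c1cc(O[Si](C(C)C)(C(C)C)C(C)C)cc(O[Si](C(C)C)(C(C)C)C(C)C)c1 | intermediate
20 | methyl (3S)-3-[3,5-bis(triisopropylsilyloxy)phenyl]-3-{4-[(2E,6E)-farnesyl]-3,5-bis(triisopropylsilyloxy)phenoxy}propanoate | COC(=O)C[C@@H](c1cc(O[Si](C(C)C)(C(C)C)C(C)C)cc(O[Si](C(C)C)(C(C)C)C(C)C)c1)Oc1cc(O[Si](C(C)C)(C(C)C)C(C)C)c(C/C=C(\C)CC/C=C(\C)CCC=C(C)C)c(O[Si](C(C)C)(C(C)C)C(C)C)c1 | intermediate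
21 | (3S)-3-[3,5-bis(triisopropylsilyloxy)phenyl]-3-{4-[(2E,6E)-farnesyl]-3,5-bis(triisopropylsilyloxy)phenoxy}propanoic acid | OC(=O)C[C@@H](c1cc(O[Si](C(C)C)(C(C)C)C(C)C)cc(O[Si](C(C)C)(C(C)C)C(C)C)c1)Oc1cc(O[Si](C(C)C)(C(C)C)C(C)C)c(C/C=C(\C)CC/C=C(\C)CCC=C(C)C)c(O[Si](C(C)C)(C(C)C)C(C)C)c1 | intermediate
22 | mixed anhydride of 21 with trifluoroacetic acid | O=C(OC(=O)C(F)(F)F)C[C@@H](c1cc(O[Si](C(C)C)(C(C)C)C(C)C)cc(O[Si](C(C)C)(C(C)C)C(C)C)c1)Oc1cc(O[Si](C(C)C)(C(C)C)C(C)C)c(C/C=C(\C)CC/C=C(\C)CCC=C(C)C)c(O[Si](C(C)C)(C(C)C)C(C)C)c1 | intermediate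
23 | (2S)-6-[(2E,6E)-farnesyl]-5,7,3',5'-tetrakis(triisopropylsilyloxy)flavanone | CC(C)=CCC/C(C)=C/CC/C(C)=C/Cc1c(O[Si](C(C)C)(C(C)C)C(C)C)cc2c(c1O[Si](C(C)C)(C(C)C)C(C)C)C(=O)C[C@@H](c1cc(O[Si](C(C)C)(C(C)C)C(C)C)cc(O[Si](C(C)C)(C(C)C)C(C)C)c1)O2 | intermediate
24 | (2S)-6-[(2E,6E)-farnesyl]-5,7,3',5'-tetrahydroxyflavanone | CC(C)=CCC/C(C)=C/CC/C(C)=C/Cc1c(O)cc2c(c1O)C(=O)C[C@@H](c1cc(O)cc(O)c1)O2 | target

## Step count and least certain steps

Total: 12 steps. Longest linear sequence: 8 steps (steps 1, 2, 3, 5, 9, 10, 11, 12). Step 4 and steps 6–8 are side branches.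

**Step 5 (key step).** The vinylogous-ester character of 6 may slow its electrocyclic opening so much that 10 is consumed first, by the 1,3-shift of silicon to carbon or by oligomerization. The phenol product may also trap the vinylketene as an aryl ester. The fallback sets out from 1 and comes back to the route at 15, building ring A from an existing aromatic ring. Phloroglucinol is C-alkylated with 1 (DBU, THF) to give 2-[(2E,6E)-farnesyl]benzene-1,3,5-triol F1. The unhindered hydroxyl para to the chain is acylated selectively (pivaloyl chloride, pyridine, −40 °C) to give 4-farnesyl-3,5-dihydroxyphenyl pivalate F2. The two flanking hydroxyls are silylated (TIPSOTf, 2,6-lutidine) to give 4-farnesyl-3,5-bis(triisopropylsilyloxy)phenyl pivalate F3. Reductive removal of the ester (i-Bu2AlH, CH2Cl2, −78 °C) gives 15.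

**Step 4.** Monolithium acetylide may disproportionate before oxygen transfer is complete. The unhindered parent ynolate may be silylated on carbon, giving a silylketene. The volatile product may be lost on isolation. The fallback does not draw on acetylene 7: it sets out from purchased triisopropyl(vinyloxy)silane F4 and comes back to the route at 10, following the classical halogenation–dehydrohalogenation route to ynol ethers. Bromine addition (CH2Cl2, −78 °C) gives (1,2-dibromoethoxy)triisopropylsilane F5. Loss of HBr with Et3N gives [(Z)-2-bromovinyloxy]triisopropylsilane F6. A second elimination with LiN(i-Pr)2 (THF, −78 °C) and a cold proton quench gives 10.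

**Step 2.** Alkoxide-rich conditions may isomerize the skipped enyne through its doubly activated CH2 group, and oxygen transfer to the acetylide may stop short. The fallback sets out from 1 and comes back to the route at 6 by the ynol ether–hydrolysis sequence. Lithium ethoxyacetylide (ethoxyacetylene, n-BuLi) is alkylated with 1 in THF–DMPU to give (4E,8E)-1-ethoxy-5,9,13-trimethyltetradeca-4,8,12-trien-1-yne F7. Ketene cycloaddition gives 3-ethoxy-2-farnesylcyclobut-2-en-1-one F8. Cold dilute aqueous HCl in THF hydrolyses the vinylogous ester to 2-farnesyl-3-hydroxycyclobut-2-en-1-one F9. O-silylation (TIPSCl, Et3N, CH2Cl2) gives 6.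

**Step 9.** The activated alcohol has acidic α-hydrogens next to the ester, so β-elimination to the cinnamate may compete with substitution by the moderately acidic phenol. The fallback sets out from 19 (and uses 15) and comes back to the route at 21; it removes the acidifying carbonyl before the etherification. Reduction of 19 (LiBH4, THF) gives (1R)-1-[3,5-bis(triisopropylsilyloxy)phenyl]propane-1,3-diol F10. Selective silylation of the primary hydroxyl (TBSCl, imidazole, 0 °C) gives (1R)-1-[3,5-bis(triisopropylsilyloxy)phenyl]-3-(tert-butyldimethylsilyloxy)propan-1-ol F11. Mitsunobu etherification with 15 gives the (3S)-aryl ether F12. Pyridinium p-toluenesulfonate in methanol frees the primary alcohol, (3S)-3-[3,5-bis(triisopropylsilyloxy)phenyl]-3-[4-farnesyl-3,5-bis(triisopropylsilyloxy)phenoxy]propan-1-ol F13. Oxidation with PhI(OAc)2 and catalytic TEMPO in aqueous acetonitrile gives 21.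

**Step 11.** The trifluoroacetic acid released may protonate the chain alkenes (cyclization or trifluoroacetate addition), and the anhydride may trifluoroacetylate the ring between molecules. The fallback sets out from 15 and 19 and comes back to the route at 23; it replaces the electrophilic closure by an anionic one (Parham cyclization). Monobromination of 15 (N-bromosuccinimide, CH2Cl2, −78 °C) gives 2-bromo-4-farnesyl-3,5-bis(triisopropylsilyloxy)phenol F14. Compound 19 is converted with N,O-dimethylhydroxylamine hydrochloride and i-PrMgCl into (3R)-3-[3,5-bis(triisopropylsilyloxy)phenyl]-3-hydroxy-N-methoxy-N-methylpropanamide F15. Mitsunobu coupling of F14 and F15 gives the (3S)-bromoaryl ether amide F16. Bromine–lithium exchange (t-BuLi, THF, −95 °C) and attack of the aryllithium on the amide give 23 after work-up.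

## Further compounds

F1 | step 5 | 2-[(2E,6E)-farnesyl]benzene-1,3,5-triol | CC(C)=CCC/C(C)=C/CC/C(C)=C/Cc1c(O)cc(O)cc1O
F2 | step 5 | 4-[(2E,6E)-farnesyl]-3,5-dihydroxyphenyl 2,2-dimethylpropanoate | CC(C)=CCC/C(C)=C/CC/C(C)=C/Cc1c(O)cc(OC(=O)C(C)(C)C)cc1O
F3 | step 5 | 4-[(2E,6E)-farnesyl]-3,5-bis(triisopropylsilyloxy)phenyl 2,2-dimethylpropanoate | CC(C)=CCC/C(C)=C/CC/C(C)=C/Cc1c(O[Si](C(C)C)(C(C)C)C(C)C)cc(OC(=O)C(C)(C)C)cc1O[Si](C(C)C)(C(C)C)C(C)C
F4 | step 4 | triisopropyl(vinyloxy)silane | C=CO[Si](C(C)C)(C(C)C)C(C)C
F5 | step 4 | (1,2-dibromoethoxy)triisopropylsilane | BrCC(Br)O[Si](C(C)C)(C(C)C)C(C)C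
F6 | step 4 | [(Z)-2-bromovinyloxy]triisopropylsilane | Br/C=C\O[Si](C(C)C)(C(C)C)C(C)C
F7 | step 2 | (4E,8E)-1-ethoxy-5,9,13-trimethyltetradeca-4,8,12-trien-1-yne | CC(C)=CCC/C(C)=C/CC/C(C)=C/CC#COCC
F8 | step 2 | 3-ethoxy-2-[(2E,6E)-farnesyl]cyclobut-2-en-1-one | CC(C)=CCC/C(C)=C/CC/C(C)=C/CC1=C(OCC)CC1=O
F9 | step 2 | 2-[(2E,6E)-farnesyl]-3-hydroxycyclobut-2-en-1-one | CC(C)=CCC/C(C)=C/CC/C(C)=C/CC1=C(O)CC1=O
F10 | step 9 | (1R)-1-[3,5-bis(triisopropylsilyloxy)phenyl]propane-1,3-diol | OCC[C@@H](O)c1cc(O[Si](C(C)C)(C(C)C)C(C)C)cc(O[Si](C(C)C)(C(C)C)C(C)C)c1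
F11 | step 9 | (1R)-1-[3,5-bis(triisopropylsilyloxy)phenyl]-3-(tert-butyldimethylsilyloxy)propan-1-ol | CC(C)(C)[Si](C)(C)OCC[C@@H](O)c1cc(O[Si](C(C)C)(C(C)C)C(C)C)cc(O[Si](C(C)C)(C(C)C)C(C)C)c1
F12 | step 9 | tert-butyl{(3S)-3-[3,5-bis(triisopropylsilyloxy)phenyl]-3-[4-farnesyl-3,5-bis(triisopropylsilyloxy)phenoxy]propoxy}dimethylsilane | CC(C)(C)[Si](C)(C)OCC[C@@H](c1cc(O[Si](C(C)C)(C(C)C)C(C)C)cc(O[Si](C(C)C)(C(C)C)C(C)C)c1)Oc1cc(O[Si](C(C)C)(C(C)C)C(C)C)c(C/C=C(\C)CC/C=C(\C)CCC=C(C)C)c(O[Si](C(C)C)(C(C)C)C(C)C)c1
F13 | step 9 | (3S)-3-[3,5-bis(triisopropylsilyloxy)phenyl]-3-[4-farnesyl-3,5-bis(triisopropylsilyloxy)phenoxy]propan-1-ol | OCC[C@@H](c1cc(O[Si](C(C)C)(C(C)C)C(C)C)cc(O[Si](C(C)C)(C(C)C)C(C)C)c1)Oc1cc(O[Si](C(C)C)(C(C)C)C(C)C)c(C/C=C(\C)CC/C=C(\C)CCC=C(C)C)c(O[Si](C(C)C)(C(C)C)C(C)C)c1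
F14 | step 11 | 2-bromo-4-[(2E,6E)-farnesyl]-3,5-bis(triisopropylsilyloxy)phenol | CC(C)=CCC/C(C)=C/CC/C(C)=C/Cc1c(O[Si](C(C)C)(C(C)C)C(C)C)cc(O)c(Br)c1O[Si](C(C)C)(C(C)C)C(C)C
F15 | step 11 | (3R)-3-[3,5-bis(triisopropylsilyloxy)phenyl]-3-hydroxy-N-methoxy-N-methylpropanamide | CON(C)C(=O)C[C@@H](O)c1cc(O[Si](C(C)C)(C(C)C)C(C)C)cc(O[Si](C(C)C)(C(C)C)C(C)C)c1
F16 | step 11 | (3S)-3-[3,5-bis(triisopropylsilyloxy)phenyl]-3-[2-bromo-4-farnesyl-3,5-bis(triisopropylsilyloxy)phenoxy]-N-methoxy-N-methylpropanamide | CON(C)C(=O)C[C@@H](c1cc(O[Si](C(C)C)(C(C)C)C(C)C)cc(O[Si](C(C)C)(C(C)C)C(C)C)c1)Oc1cc(O[Si](C(C)C)(C(C)C)C(C)C)c(C/C=C(\C)CC/C=C(\C)CCC=C(C)C)c(O[Si](C(C)C)(C(C)C)C(C)C)c1Br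
A1 | alternative 1 | (3R)-1-[3-farnesyl-6-hydroxy-2,4-bis(methoxymethoxy)phenyl]-3-[3,5-bis(methoxymethoxy)phenyl]-3-(triisopropylsilyloxy)propan-1-one | CC(C)=CCC/C(C)=C/CC/C(C)=C/Cc1c(OCOC)cc(O)c(c1OCOC)C(=O)C[C@H](c1cc(OCOC)cc(OCOC)c1)O[Si](C(C)C)(C(C)C)C(C)C
A2 | alternative 1 | 4-[(2E,6E)-farnesyl]-3,5-bis(methoxymethoxy)benzyne | COCOC1=C(C/C=C(\C)CC/C=C(\C)CCC=C(C)C)C(OCOC)=CC#C1
A3 | alternative 1 | (3R)-3-[3,5-bis(methoxymethoxy)phenyl]-3-(triisopropylsilyloxy)propanoic acid | OC(=O)C[C@H](c1cc(OCOC)cc(OCOC)c1)O[Si](C(C)C)(C(C)C)C(C)C
A4 | alternative 2 | (2S)-6-[(2E,6E)-farnesyl]-5,7-dihydroxy-3',5'-bis(methoxymethoxy)flavanone | CC(C)=CCC/C(C)=C/CC/C(C)=C/Cc1c(O)cc2c(c1O)C(=O)C[C@@H](c1cc(OCOC)cc(OCOC)c1)O2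
A5 | alternative 2 | methyl 2-[(2E,6E)-farnesyl]-4-[(2S)-2-[3,5-bis(methoxymethoxy)phenyl]-4-oxo-3,4-dihydro-2H-pyran-6-yl]-3-oxobutanoate | COC(=O)C(C/C=C(\C)CC/C=C(\C)CCC=C(C)C)C(=O)CC1=CC(=O)C[C@@H](c2cc(OCOC)cc(OCOC)c2)O1
A6 | alternative 3 | (2S)-6-[(2E,6E)-farnesyl]-5,7,3',5'-tetrakis(tert-butyldimethylsilyloxy)flavanone | CC(C)=CCC/C(C)=C/CC/C(C)=C/Cc1c(O[Si](C)(C)C(C)(C)C)cc2c(c1O[Si](C)(C)C(C)(C)C)C(=O)C[C@@H](c1cc(O[Si](C)(C)C(C)(C)C)cc(O[Si](C)(C)C(C)(C)C)c1)O2
A7 | alternative 3 | 2-diazo-1-[2-{[3,5-bis(tert-butyldimethylsilyloxy)phenyl]methoxy}-5-farnesyl-4,6-bis(tert-butyldimethylsilyloxy)phenyl]ethan-1-one | [N-]=[N+]=CC(=O)c1c(OCc2cc(O[Si](C)(C)C(C)(C)C)cc(O[Si](C)(C)C(C)(C)C)c2)cc(O[Si](C)(C)C(C)(C)C)c(C/C=C(\C)CC/C=C(\C)CCC=C(C)C)c1O[Si](C)(C)C(C)(C)C
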